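# Proposed synthesis of CNP0152458.1 (37) through oxidative cleavage of a sacrificial ring B

## Analysis of the target

Compound 37 is a 6,7-seco-ent-kaurane of the spirolactone type; ent-kaurane numbering is used, and the hydroxymethyl on C4 is called C18. Ring A (C1–C5, C10) is a cyclohexane that shares only C10 with a δ-lactone (C7, O, C20, C10, C9, C8). The lactone is fused through C8–C9 to a bicyclo[3.2.1]octane (ring C: C8, C9, C11–C14; ring D: C8, C14, C13, C16, C15) that carries the C15 ketone, the exocyclic C16=C17 methylene and the C11 hydroxyl. There are seven stereocentres: on ring A, H5 is trans to C20, the C4 methyl is cis and C18 trans to C20; on the bicycle, H9 and the C15–C16 bridge lie on the same face of ring C, the C11 hydroxyl is equatorial on the opposite face, and C11 is cis to C1 across the lactone ring. C8 and C10 are quaternary and flank C9, so the C8–C9–C10 triad is the most crowded part of the molecule. The sensitive groups are the α-methylene cyclopentanone (a Michael acceptor), the β-keto lactone with non-enolisable C8 (opened by alkoxides in a retro-Claisen sense) and three free hydroxyls that must be told apart from a fourth oxygen at C15. The difficulty lies in making the spiro centre and the quaternary C8 and in ordering the oxidation states at C6, C7, C11 and C15. The plan rests on one feature: C7, C8, C9 and C10 of the lactone together with C5 and C6 are the six atoms of a former cyclohexane ring B cut between C6 and C7, with C7 at the acid level esterified by the C20 oxygen and C6 a one-carbon branch on C5.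

## Retrosynthetic reasoning

**Endgame adjustments.** 37 is traced to its bis-silyl ether 36, and the C16–C17 bond is cut to give hydroxy ketone 33. C8 is quaternary, so the C15 ketone can only enolise towards C16 and the methylene can be added last, when nothing else has to survive it. 33 comes from diol 32 by oxidation of the C15 carbinol alone.

**C9–C11 and C8–C15.** Both bonds are cut at once, which opens the bicyclooctane of 32 to dialdehyde 30. They are cut here because C9 and C8 are the β- and α-carbons of an unsaturated lactone. In the forward sense a ketyl radical at C11 adds to the β-carbon, and the enolate left at C8 closes ring D by aldol addition to C15. One operation gives two rings, the quaternary C8 and four stereocentres (C8, C9, C11, C13). The side chain is symmetrical (C13 carries two identical arms), so it needs no stereocentre of its own.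

**Masked aldehydes and C6.** 30 goes back to diene 29 (each terminal alkene is a latent aldehyde), and 29 to alcohol 28 and aldehyde 27. C6 has to be reduced and silylated before the cascade, because a C6 aldehyde would trap the C8 enolate.

**C6–C7 (key disconnection).** Reconnecting C6 to C7 and breaking the O–C7 bond turns 27 into the trans-decalin α-ketol 25, through its bridged hemiketal 26. The cut is made here because it converts the spiro centre C10 and its neighbours C5 and C4 into ordinary trans-decalin stereocentres. The lactone also needs no separate esterification: the forward cleavage has to break one bond only and leaves C7 already attached to the C20 oxygen.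

**C6 oxygen and C8–C14.** 25 comes from 24 by freeing the C20 carbinol, and 24 from enone 23 by oxidation of the α′-enolate. The C8–C14 bond of 23 is cut to iodoenone 17 and alkyl iodide 21 (used as zinc reagent 22). A cross-coupling at the vinylic α-carbon is preferred to enolate alkylation, which would be slow with a β-branched halide and would not leave the enone in place. 21 is made from malonate 18 through ester 19 and alcohol 20.

**Carbonyl transposition in ring B.** 17 is traced through enone 16, alkene 15 and enol triflate 14 to ketone 13. The ring B oxygen of the annulation product sits at C9 and has to be moved to C7; C10 is quaternary, so each of these steps has only one regiochemical course.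

**C20.** 13 comes from hydroxy ketone 12, and 12 from propenyl compound 10 and allyl compound 9 by isomerisation and cleavage. The allyl group is degraded while C9 is still a ketal (11) and while it is the only alkene in the molecule.

**C3 and C4.** 9 is reached from tosylhydrazone 8 and ketone 7; the C3 carbonyl is a relic of the annulation and is removed. 7 and alcohol 6 come from enone 5 by reductive hydroxymethylation, which sets C4 and C5 relative to C10 in one step.

**Ring A/B assembly.** 5 is the mono-ketal of enedione 4, which comes from 1 and 2 through triketone 3 by a catalytic asymmetric annulation. This is the only step where absolute configuration is introduced.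

## Alternatives that were turned down

**Alternative 1:** The C13–C14 bond of the bicyclooctane is cut, leaving a seven-membered enone ring (C8, C9, C11, C12, C13, C16, C15) with a one-carbon radical precursor on C8. In the forward step a primary C14 radical adds across that ring to C13 under radical-chain conditions, closing the five- and six-membered rings together and giving ketone A1.
- For it: the addition is polarity-matched and geometrically constrained, so C13 is set without choice. C11 (ketone) and C15 (ether) arrive already differentiated, and no competition between two aldehydes can arise. On these two points it is stronger than the chosen route, whose cascade (step 24) and C15 oxidation (step 25) both depend on selectivity.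
- Against it: the substrate must already contain the spirolactone with the quaternary C8, C9 and C10 in place and a seven-membered ring fused to it, so the hardest region is moved to an earlier, unsolved stage. C11 arrives as a ketone, and hydride would approach it from the open face and give the axial, wrong carbinol. C9 is α to that ketone and can epimerise.
- Comparison: the chosen strategy offers a precursor (25) made entirely by decalin chemistry and a C11 carbinol formed directly at the alcohol level.

**Alternative 2:** The C4–C5 bond of ring A is cut. In the forward step the silyl ketene acetal of a δ-lactone, whose ring oxygen sits on an allylic carbon (C2), rearranges [3,3]: C2–O breaks, C4–C5 forms, and the ring contracts to cyclohexene acid A2.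
- For it: chirality is transferred stereospecifically to the vicinal C4/C5 pair and tied to C10. C6 arrives at the acid level on C5, and C3 is never oxygenated. Here it is stronger than the chosen route, which spends two steps removing the C3 oxygen and several more moving a carbonyl from C9 to C7.
- Against it: A2 is ring A only. The lactone, C8, C9, the bicyclooctane and four stereocentres remain to be built from a saturated three-carbon chain on C10. A ring alkene, a silane (the masked C20 hydroxyl) and two different benzyl-type ethers still have to be processed. The outcome at C4/C5 depends on both the geometry of a trisubstituted alkene and a boat-versus-chair preference.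
- Comparison: the chosen strategy sets the same three ring-A centres by an annulation and a reductive alkylation of very predictable outcome, and then uses ring B itself as the template for the lactone.

**Alternative 3:** The C9–C10 bond is cut. In the forward step a preformed bicyclooctane dione acid is esterified with the C20 carbinol of a ring-A enal (C10=C5–C6), and the C9 enolate of the C11 ketone adds to C10. This forms the spiro centre, closes the δ-lactone and gives A3.
- For it: it is the most convergent plan, with two halves of similar size joined by an ester, and A3 already carries the C15 ketone and the C6 aldehyde. In longest linear sequence it would be shorter than the chosen route.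
- Against it: the acceptor carbon is the fully substituted β-carbon of a tetrasubstituted enal, and the nucleophile is a tertiary enolate carbon next to the quaternary C8. A quaternary centre must therefore form beside another one in a reversible addition. Enolisation can also occur at C12 or C16. Three new centres (C9, C10, C5) must be controlled relative to two independently made enantiopure fragments. The C11 ketone must later be reduced selectively and from the hindered face.
- Comparison: the chosen strategy has one source of chirality, fixes C10 and C5 before any crowding exists, and forms the lactone through an O–C bond that is under no steric stress.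

Key step: step 20

## Remarks on the chemistry

- C18 is carried as a tert-butyldiphenylsilyl (TBDPS) ether and C20 as a tert-butyldimethylsilyl (TBS) ether, so that C20 alone can be freed before step 20.
- Assumption: the C6 carbinol in 24–26, the C15 carbinol in 32 and C16 in 34 and 35 are drawn as expected (attack anti to C20; chelated aldol; exo attack). Each of these centres becomes sp2 later, so the other epimer would serve equally.

## Steps

Step 1
Reactants: 1 2-allylcyclohexane-1,3-dione; 2 pent-1-en-3-one
Product: 4 (S)-8a-allyl-5-methyl-3,4,8,8a-tetrahydronaphthalene-1,6(2H,7H)-dione, via triketone 3 (not isolated)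
Conditions: Et3N (cat.), MeCN, rt; then D-phenylalanine, (1R)-(−)-10-camphorsulfonic acid, DMF, 30→70 °C
Reagents that add atoms: none
Why: Robinson annulation: amine-promoted Michael addition gives triketone 3, which the amino acid closes by enamine-mediated intramolecular aldol condensation. The D-configured catalyst selects the ring carbonyl that leaves the allyl-bearing C10 with the configuration of 37, the mirror image of the series obtained with the L-amino acid.

Step 2
Reactants: 4 enedione
Product: 5 C9 ethylene ketal of 4
Conditions: ethylene glycol, TsOH·H2O (cat.), 4 Å molecular sieves, rt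
Reagents that add atoms: ethylene glycol, OCCO
Why: Chemoselective acid-catalysed ketalisation: the saturated C9 ketone reacts faster than the conjugated C3 carbonyl. The dioxolane shields C9 from the dissolving metal of step 3.

Step 3
Reactants: 5 ketal enone
Product: 6 trans-fused 4-hydroxymethyl-4-methyl-3-ketone
Conditions: Li, NH3/THF, t-BuOH (1 equiv), −78 °C; isoprene; NH3 removed; CH2O (gas), THF, −78→−30 °C; then H2O
Reagents that add atoms: formaldehyde, C=O
Why: Dissolving-metal (Birch-type) reduction of the enone gives, after axial protonation at C5, the trans-fused lithium enolate, which is trapped at C4 by monomeric formaldehyde (reductive hydroxymethylation, an aldol addition). The electrophile approaches anti to the axial C10 allyl group, so C18 ends trans and the methyl cis to C20, with H5 trans to C20; the isolated alkene and the ketal are inert.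

Step 4
Reactants: 6 keto alcohol
Product: 7 C18 TBDPS ether
Conditions: t-BuPh2SiCl, imidazole, DMF, rt
Reagents that add atoms: tert-butyl(chloro)diphenylsilane, CC(C)(C)[Si](Cl)(c1ccccc1)c1ccccc1
Why: Imidazole-promoted silylation of the primary hydroxyl; the acid-stable silyl ether blocks retro-aldol loss of formaldehyde and lasts until step 27.

Step 5
Reactants: 7 silyl ether ketone
Product: 8 C3 tosylhydrazone
Conditions: TsNHNH2, EtOH, 70 °C
Reagents that add atoms: 4-methylbenzenesulfonohydrazide, Cc1ccc(cc1)S(=O)(=O)NN
Why: Condensation of the only free ketone with the sulfonyl hydrazide under neutral conditions, which leave the C9 ketal in place; 4,4-disubstituted 3-ketones of this kind form tosylhydrazones on heating.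

Step 6
Reactants: 8 tosylhydrazone
Product: 9 3-deoxy trans-decalin
Conditions: catecholborane, CHCl3, 0 °C→rt; then NaOAc·3H2O, 60 °C
Reagents that add atoms: none
Why: Hydroboration of the C=N bond, acetate-induced loss of sulfinate and loss of N2 from the diazene give the methylene group (Kabalka variant of the Caglioti reduction). The conditions are neutral, and catecholborane does not hydroborate the terminal alkene at this temperature.

Step 7
Reactants: 9 allyl compound
Product: 10 (E)-prop-1-enyl compound
Conditions: RuHCl(CO)(PPh3)3 (5 mol%), toluene, 110 °C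
Reagents that add atoms: none
Why: Ruthenium hydride-catalysed alkene isomerisation (addition–elimination) moves the double bond into the internal position; it cannot move further because C10 is quaternary. The alkene geometry does not matter for step 8.

Step 8
Reactants: 10 propenyl compound
Product: 12 C20-hydroxy C9 ketone, via hydroxy ketal 11 (not isolated)
Conditions: O3, CH2Cl2/MeOH, −78 °C; NaBH4, −78→0 °C; then HCl (2 M aq.), THF, rt
Reagents that add atoms: ozone, [O-][O+]=O; water, O
Why: Ozonolysis of the only alkene and borohydride reduction of the ozonide give the neopentyl C20 alcohol 11 without a free aldehyde ever standing next to a ketone. Aqueous acid then hydrolyses the dioxolane, which the TBDPS ether withstands.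

Step 9
Reactants: 12 hydroxy ketone
Product: 13 C20 TBS ether
Conditions: t-BuMe2SiCl, imidazole, DMAP (cat.), DMF, rt
Reagents that add atoms: tert-butyl(chloro)dimethylsilane, CC(C)(C)[Si](C)(C)Cl
Why: Silylation under conditions that form no alkoxide, so the β-hydroxy ketone cannot lose C20 by retro-aldol. TBS is chosen because acid removes it later in the presence of the TBDPS ether.

Step 10
Reactants: 13 ketone
Product: 14 C8=C9 enol triflate
Conditions: KN(SiMe3)2, THF, −78 °C; PhNTf2, −78→0 °C
Reagents that add atoms: N-phenylbis(trifluoromethanesulfonimide), O=S(=O)(N(c1ccccc1)S(=O)(=O)C(F)(F)F)C(F)(F)F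
Why: C10 is quaternary, so the ketone enolises only towards C8; the potassium enolate is O-sulfonylated to the enol triflate.

Step 11
Reactants: 14 enol triflate
Product: 15 8-ene
Conditions: Pd(OAc)2 (5 mol%), PPh3, HCO2H, Bu3N, DMF, 60 °C
Reagents that add atoms: none
Why: Palladium-catalysed transfer hydrogenolysis: oxidative addition of the C–O bond to zerovalent palladium, formate exchange, decarboxylation to a palladium hydride and reductive elimination give the C8=C9 alkene regiospecifically.

Step 12
Reactants: 15 alkene
Product: 16 8-en-7-one
Conditions: CrO3, 3,5-dimethylpyrazole, CH2Cl2, −20 °C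
Reagents that add atoms: chromium trioxide, O=[Cr](=O)=O
Why: Allylic oxidation with the hexavalent chromium–pyrazole complex; C7 is the only allylic carbon that bears hydrogen. Oxygen delivery to the other allyl terminus (C9) is disfavoured by the adjacent quaternary C10.

Step 13
Reactants: 16 enone
Product: 17 8-iodo-8-en-7-one
Conditions: I2, pyridine, CH2Cl2, 0 °C→rt
Reagents that add atoms: iodine, II
Why: α-Iodination of the enone with iodine and pyridine (addition–elimination at the α-carbon); C8 is the only vinylic α-position, and 4,4-disubstituted cyclohexenones are good substrates.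

Step 14
Reactants: 18 diethyl diallylmalonate
Product: 19 ethyl 2-allylpent-4-enoate
Conditions: LiCl, H2O, DMSO, 160 °C
Reagents that add atoms: none
Why: Krapcho dealkoxycarbonylation: chloride attacks an ethyl group, the carboxylate loses CO2 and the enolate is protonated by water.

Step 15
Reactants: 19 ester
Product: 20 2-allylpent-4-en-1-ol
Conditions: LiAlH4, Et2O, 0 °C
Reagents that add atoms: none
Why: Hydride reduction of the ester to the primary alcohol; the terminal alkenes are inert.

Step 16
Reactants: 20 alcohol
Product: 21 4-(iodomethyl)hepta-1,6-diene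
Conditions: I2, PPh3, imidazole, CH2Cl2, 0 °C
Reagents that add atoms: iodine, II
Why: Appel-type iodination: phosphonium activation of the primary hydroxyl and SN2 displacement by iodide.

Step 17
Reactants: 17 iodoenone; 21 alkyl iodide
Product: 23 8-(2-allylpent-4-en-1-yl)-8-en-7-one, via alkylzinc iodide 22 (not isolated)
Conditions: 21, Zn dust, LiCl, THF, 40 °C; then 17, PdCl2(dppf) (5 mol%), THF/DMA, 50 °C
Reagents that add atoms: none
Why: Zinc inserts into the primary C–I bond to give 22, and Negishi coupling joins C14 to C8 (oxidative addition of C8–I to zerovalent palladium, transmetalation, reductive elimination; the bidentate diphosphine suppresses β-hydride elimination). The organozinc adds neither to the enone nor to the silyl ethers.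

Step 18
Reactants: 23 enone
Product: 24 6-hydroxy-7-keto-8-ene with C20 TBS ether
Conditions: KN(SiMe3)2, THF, −78 °C; 2-(phenylsulfonyl)-3-phenyloxaziridine, −78 °C; NH4Cl (aq.)
Reagents that add atoms: 2-(phenylsulfonyl)-3-phenyloxaziridine, O=S(=O)(N1OC1c1ccccc1)c1ccccc1
Why: Kinetic deprotonation takes the α′-hydrogen at C6 (cross-conjugated enolate), and the N-sulfonyloxaziridine transfers oxygen to that carbon. Attack anti to the axial C20 substituent and the axial C4 methyl puts the hydroxyl trans to C20; the centre becomes a carbonyl carbon in step 20.

Step 19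
Reactants: 24 ketol silyl ether
Product: 25 6-hydroxy-7-keto-8-ene with free C20 carbinol
Conditions: HCl (1 M aq.), THF, 0 °C→rt
Reagents that add atoms: none
Why: Acid hydrolysis removes the primary TBS ether, while the markedly more acid-stable TBDPS ether stays. Methanol is avoided so that the C7 ketone cannot be locked as a mixed methyl ketal with the freed C20 hydroxyl.

Step 20
Reactants: 25 α-ketol with free C20 carbinol
Product: 27 unsaturated spirolactone C6 aldehyde, via bridged hemiketal 26 (not isolated)
Conditions: Pb(OAc)4 (1.2 equiv), benzene/CH2Cl2, 0 °C→rt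
Reagents that add atoms: none
Why: In the aprotic medium the C20 hydroxyl adds reversibly to the C7 ketone (6-exo-trig) to give the 2-oxabicyclo[2.2.2]octene hemiketal 26, in which the C6 hydroxyl and the new C7 hydroxyl are gauche whichever way C6 is configured, so a five-membered cyclic lead diester can form. Two-electron fragmentation of that diester (tetravalent lead to divalent lead) breaks C6–C7, makes C7 the lactone carbonyl already bonded to the C20 oxygen and leaves C6 as the aldehyde, so the δ-lactone ring (C7, O, C20, C10, C9, C8) is closed by the hemiketal oxygen and not by a separate esterification. The closest known reaction type is the Criegee cleavage of α-ketols and α-hydroxy hemiketals to ester plus aldehyde, the scission that relates 6-hydroxy-7,20-hemiketal ent-kauranes to their 6,7-seco spirolactones. No stereocentre is formed: C4, C5 and C10 are spectators and C6 becomes sp2. The step needs cleavage of this one bond only: C6–C7 is the sole vicinally dioxygenated pair, C18 is silylated so that no competing hemiketal can form, and the isolated alkenes and the enone are inert to the reagent at room temperature. The cis relationship of C7 and C10 across C8=C9, fixed by the former ring, gives the unsaturated lactone directly with the right geometry.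

Step 21
Reactants: 27 lactone aldehyde
Product: 28 C6 alcohol
Conditions: NaBH4, MeOH/CH2Cl2, −40 °C
Reagents that add atoms: none
Why: Borohydride reduces the aldehyde much faster than it adds to the α-substituted unsaturated lactone at low temperature. The reduction is needed because a C6 aldehyde would intercept the C8 enolate in step 24.

Step 22
Reactants: 28 alcohol
Product: 29 C6 TBS ether
Conditions: t-BuMe2SiCl, imidazole, DMF, rt
Reagents that add atoms: tert-butyl(chloro)dimethylsilane, CC(C)(C)[Si](C)(C)Cl
Why: Standard imidazole-promoted silylation of the primary alcohol.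

Step 23
Reactants: 29 diene
Product: 30 dialdehyde
Conditions: O3, CH2Cl2/MeOH, pyridine (cat.), Sudan red 7B, −78 °C; then PPh3
Reagents that add atoms: ozone, [O-][O+]=O
Why: Ozone cleaves the two electron-rich terminal alkenes much faster than the electron-poor trisubstituted lactone alkene (indicator-controlled ozonolysis with reductive work-up). Both arms end as CH2–CHO, so C13 stays prochiral.

Step 24
Reactants: 30 dialdehyde
Product: 32 bicyclooctane 11,15-diol, via samarium enolate 31 (not isolated)
Conditions: SmI2 (2.5 equiv, slow addition), t-BuOH, THF, −78 °C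
Reagents that add atoms: none
Why: Ketyl–olefin/aldol cascade of a dialdehyde: the ketyl radical of one aldehyde adds 6-endo-trig to the β-carbon C9 from the lactone face anti to the C5 branch of C10, through a chair-like transition state in which samarium bridges the ketyl and lactone oxygens (C11 hydroxyl cis to C7) and the spectator arm is equatorial, away from the syn-axial O–Sm group (this fixes C13). A second electron gives enolate 31, which closes ring D by aldol addition to the remaining aldehyde from the only face its tether can reach and so fixes the quaternary C8. Slow addition of the divalent samarium reagent keeps the competing pinacol coupling down.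

Step 25
Reactants: 32 diol
Product: 33 11-hydroxy-15-ketone
Conditions: Dess–Martin periodinane (1.05 equiv), NaHCO3, CH2Cl2, −20→0 °C
Reagents that add atoms: none
Why: Periodinane oxidation with only a slight excess: the C15 carbinol sits on the open exo face of the five-membered ring, whereas the C11 carbinol is gauche to two branches of the quaternary spiro carbon C10 and exchanges onto iodine more slowly. The β-keto lactone formed cannot enolise towards C8 and is stable to the buffered conditions.

Step 26
Reactants: 33 hydroxy ketone
Product: 36 bis-silyl ether of the target, via Mannich base 34 (not isolated), via ammonium iodide 35 (not isolated)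
Conditions: LiN(SiMe3)2 (2.2 equiv), THF, −78 °C; N,N-dimethylmethyleneiminium iodide, −78 °C→rt; MeI, CH2Cl2; NaHCO3 (aq.)
Reagents that add atoms: N,N-dimethylmethyleneiminium iodide (Eschenmoser's salt), C=[N+](C)C.[I-]
Why: C8 is quaternary, so the C15 ketone enolises only towards C16 (the second equivalent of base takes the C11 hydroxyl proton). Mannich reaction with the iminium salt gives 34, N-methylation gives 35, and mild base eliminates trimethylamine (E1cB) to the exocyclic enone.

Step 27
Reactants: 36 bis-silyl ether
Product: 37 CNP0152458.1
Conditions: HF·pyridine, pyridine/THF, 0 °C→rt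
Reagents that add atoms: none
Why: Fluoride-mediated cleavage of both silyl ethers under buffered acidic conditions, which the α-methylene ketone and the β-keto lactone tolerate; alkoxide or basic fluoride would add to the enone or open the lactone.

## Compound list

1 | 2-allylcyclohexane-1,3-dione | C=CCC1C(=O)CCCC1=O | starting material
2 | pent-1-en-3-one | CCC(=O)C=C | starting material
3 | 2-allyl-2-(3-oxopentyl)cyclohexane-1,3-dione | C=CCC1(CCC(=O)CC)C(=O)CCCC1=O | intermediate (not isolated)
4 | (S)-8a-allyl-5-methyl-3,4,8,8a-tetrahydronaphthalene-1,6(2H,7H)-dione (C3/C9 dione with C4=C5; C10 as in the target) | C=CC[C@@]12CCC(=O)C(C)=C1CCCC2=O | intermediate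
5 | C9 ethylene ketal of 4 (9,9-ethylenedioxy-4-en-3-one) | C=CC[C@@]12CCC(=O)C(C)=C1CCCC23OCCO3 | intermediate
6 | trans-decalin 3-ketone 9-ketal with 10-allyl; 4-methyl cis and 4-hydroxymethyl (C18) trans to the allyl group; H5 trans to allyl | C=CC[C@@]12CCC(=O)[C@](C)(CO)[C@H]1CCCC23OCCO3 | intermediate
7 | C18 tert-butyldiphenylsilyl ether of 6 | C=CC[C@@]12CCC(=O)[C@](C)(CO[Si](c4ccccc4)(c5ccccc5)C(C)(C)C)[C@H]1CCCC23OCCO3 | intermediate
8 | C3 tosylhydrazone of 7 | C=CC[C@@]12CCC(=NNS(=O)(=O)c6ccc(C)cc6)[C@](C)(CO[Si](c4ccccc4)(c5ccccc5)C(C)(C)C)[C@H]1CCCC23OCCO3 | intermediate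
9 | 3-deoxy compound: 10-allyl-18-silyloxy trans-decalin 9-ketal | C=CC[C@@]12CCC[C@](C)(CO[Si](c4ccccc4)(c5ccccc5)C(C)(C)C)[C@H]1CCCC23OCCO3 | intermediate
10 | 10-[(E)-prop-1-enyl] analogue of 9 | C/C=C/[C@@]12CCC[C@](C)(CO[Si](c4ccccc4)(c5ccccc5)C(C)(C)C)[C@H]1CCCC23OCCO3 | intermediate
11 | 10-hydroxymethyl (C20 alcohol) 9-ketal | OC[C@@]12CCC[C@](C)(CO[Si](c4ccccc4)(c5ccccc5)C(C)(C)C)[C@H]1CCCC23OCCO3 | intermediate (not isolated)
12 | 10-hydroxymethyl 9-ketone | OC[C@@]12CCC[C@](C)(CO[Si](c4ccccc4)(c5ccccc5)C(C)(C)C)[C@H]1CCCC2=O | intermediate
13 | C20 tert-butyldimethylsilyl ether of 12 | CC(C)(C)[Si](C)(C)OC[C@@]12CCC[C@](C)(CO[Si](c4ccccc4)(c5ccccc5)C(C)(C)C)[C@H]1CCCC2=O | intermediate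
14 | 8-en-9-yl triflate | CC(C)(C)[Si](C)(C)OC[C@@]12CCC[C@](C)(CO[Si](c4ccccc4)(c5ccccc5)C(C)(C)C)[C@H]1CCC=C2OS(=O)(=O)C(F)(F)F | intermediate
15 | 8-ene | CC(C)(C)[Si](C)(C)OC[C@@]12CCC[C@](C)(CO[Si](c4ccccc4)(c5ccccc5)C(C)(C)C)[C@H]1CCC=C2 | intermediate
16 | 8-en-7-one | CC(C)(C)[Si](C)(C)OC[C@@]12CCC[C@](C)(CO[Si](c4ccccc4)(c5ccccc5)C(C)(C)C)[C@H]1CC(=O)C=C2 | intermediate
17 | 8-iodo-8-en-7-one | CC(C)(C)[Si](C)(C)OC[C@@]12CCC[C@](C)(CO[Si](c4ccccc4)(c5ccccc5)C(C)(C)C)[C@H]1CC(=O)C(I)=C2 | intermediate
18 | diethyl diallylmalonate | CCOC(=O)C(CC=C)(CC=C)C(=O)OCC | starting material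
19 | ethyl 2-allylpent-4-enoate | CCOC(=O)C(CC=C)CC=C | intermediate
20 | 2-allylpent-4-en-1-ol | OCC(CC=C)CC=C | intermediate
21 | 4-(iodomethyl)hepta-1,6-diene | ICC(CC=C)CC=C | intermediate
22 | (2-allylpent-4-en-1-yl)zinc iodide | I[Zn]CC(CC=C)CC=C | intermediate (not isolated)
23 | 8-(2-allylpent-4-en-1-yl)-8-en-7-one | CC(C)(C)[Si](C)(C)OC[C@@]12CCC[C@](C)(CO[Si](c4ccccc4)(c5ccccc5)C(C)(C)C)[C@H]1CC(=O)C(CC(CC=C)CC=C)=C2 | intermediate
24 | 6-hydroxy-7-keto-8-ene, C20 TBS ether (6-OH trans to C20) | CC(C)(C)[Si](C)(C)OC[C@@]12CCC[C@](C)(CO[Si](c4ccccc4)(c5ccccc5)C(C)(C)C)[C@H]1[C@H](O)C(=O)C(CC(CC=C)CC=C)=C2 | intermediate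
25 | trans-decalin 6-hydroxy-7-keto-8-ene with free C20 carbinol (key-step precursor) | OC[C@@]12CCC[C@](C)(CO[Si](c4ccccc4)(c5ccccc5)C(C)(C)C)[C@H]1[C@H](O)C(=O)C(CC(CC=C)CC=C)=C2 | intermediate
26 | 7,20-bridged hemiketal of 25 (7-hydroxy-7,20-epoxy) | O3C[C@@]12CCC[C@](C)(CO[Si](c4ccccc4)(c5ccccc5)C(C)(C)C)[C@H]1[C@H](O)[C@]3(O)C(CC(CC=C)CC=C)=C2 | intermediate (not isolated)
27 | unsaturated spirolactone C6 aldehyde (key-step product) | C=CCC(CC=C)CC1=C[C@@]2(CCC[C@](C)(CO[Si](c3ccccc3)(c4ccccc4)C(C)(C)C)[C@H]2C=O)COC1=O | intermediate
28 | C6 alcohol of 27 | C=CCC(CC=C)CC1=C[C@@]2(CCC[C@](C)(CO[Si](c3ccccc3)(c4ccccc4)C(C)(C)C)[C@H]2CO)COC1=O | intermediate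
29 | C6 TBS ether of 28 | C=CCC(CC=C)CC1=C[C@@]2(CCC[C@](C)(CO[Si](c3ccccc3)(c4ccccc4)C(C)(C)C)[C@H]2CO[Si](C)(C)C(C)(C)C)COC1=O | intermediate
30 | dialdehyde (both arms CH2CHO) | O=CCC(CC=O)CC1=C[C@@]2(CCC[C@](C)(CO[Si](c3ccccc3)(c4ccccc4)C(C)(C)C)[C@H]2CO[Si](C)(C)C(C)(C)C)COC1=O | intermediate
31 | trivalent samarium lactone enolate and C11 alkoxide after C9–C11 closure | O=CC[C@@H]1C[C@@H](O[Sm](I)I)[C@@H]2C(=C(O[Sm](I)I)OC[C@]23CCC[C@](C)(CO[Si](c4ccccc4)(c5ccccc5)C(C)(C)C)[C@H]3CO[Si](C)(C)C(C)(C)C)C1 | intermediate (not isolated)
32 | bicyclooctane 11,15-diol (15-OH exo, syn to C7) | C1[C@H](O)[C@]23C[C@H]1C[C@@H](O)[C@H]2[C@@]1(CCC[C@](C)(CO[Si](c4ccccc4)(c5ccccc5)C(C)(C)C)[C@H]1CO[Si](C)(C)C(C)(C)C)COC3=O | intermediate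
33 | 11-hydroxy-15-ketone | C1C(=O)[C@]23C[C@H]1C[C@@H](O)[C@H]2[C@@]1(CCC[C@](C)(CO[Si](c4ccccc4)(c5ccccc5)C(C)(C)C)[C@H]1CO[Si](C)(C)C(C)(C)C)COC3=O | intermediate
34 | 16-(dimethylaminomethyl)-15-ketone (exo) | CN(C)C[C@@H]1C(=O)[C@]23C[C@H]1C[C@@H](O)[C@H]2[C@@]1(CCC[C@](C)(CO[Si](c4ccccc4)(c5ccccc5)C(C)(C)C)[C@H]1CO[Si](C)(C)C(C)(C)C)COC3=O | intermediate (not isolated)
35 | 16-(trimethylammoniomethyl)-15-ketone iodide | C[N+](C)(C)C[C@@H]1C(=O)[C@]23C[C@H]1C[C@@H](O)[C@H]2[C@@]1(CCC[C@](C)(CO[Si](c4ccccc4)(c5ccccc5)C(C)(C)C)[C@H]1CO[Si](C)(C)C(C)(C)C)COC3=O.[I-] | intermediate (not isolated)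
36 | 6-O-TBS, 18-O-TBDPS ether of the target | C=C1C(=O)[C@]23C[C@H]1C[C@@H](O)[C@H]2[C@@]1(CCC[C@](C)(CO[Si](c4ccccc4)(c5ccccc5)C(C)(C)C)[C@H]1CO[Si](C)(C)C(C)(C)C)COC3=O | intermediate
37 | CNP0152458.1 | C=C1C(=O)[C@]23C[C@H]1C[C@@H](O)[C@H]2[C@@]1(CCC[C@](C)(CO)[C@H]1CO)COC3=O | target

## Step count and least certain steps

Total: 27 steps. Longest linear sequence: 24 steps (steps 1–13 and 17–27); steps 14–16 are a three-step branch that supplies 21.

**Step 20 (key step).** The conjugated C7 ketone may hold too little of hemiketal 26 at equilibrium. Cleavage would then be slow and the oxidant consumed in acetoxylation next to the ketone, or the cleavage would run through the open ketol with acetate as external nucleophile and end in an acid derivative instead of the lactone. Fallback: from 25, periodate cleavage (NaIO4, THF/H2O) runs through the ketone hydrate and gives the (Z)-hydroxy acid aldehyde F1 (C7 carboxylic acid, C6 aldehyde, free C20 hydroxyl). Acid and carbinol are held cis on the C8=C9 double bond, so acid catalysis with removal of water, or a carbodiimide, closes the δ-lactone and returns to 27.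

**Step 24.** Three processes may intervene: pinacol coupling of the two aldehydes (they are 1,5-related), protonation of enolate 31 before the strained aldol closure, or poor discrimination between the two diastereotopic arms. Fallback, with one aldehyde at a time, from 29 to 33:
- One allyl group of 29 is cleaved with catalytic OsO4 and a limiting amount of NaIO4. This does not distinguish the arms, so only the C13 epimer mono-aldehyde F2 can be carried on and the other is lost.
- F2 undergoes the SmI2 ketyl–olefin cyclisation alone, with no second aldehyde present, to give hydroxy lactone F3.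
- LiN(iPr)2 and Me3SiCl silylate the C11 hydroxyl and convert the lactone into the silyl ketene acetal F4.
- Stoichiometric Pd(OAc)2 cyclises C8 onto the internal carbon of the remaining allyl group (5-exo, then β-hydride elimination) to the 15-methylene bicyclooctane F5.
- Ozonolysis with mildly acidic work-up cleaves the exocyclic alkene and the trimethylsilyl ether and returns to 33. This also bypasses step 25.

**Step 25.** The C11 carbinol may be oxidised as well, since two hindered secondary alcohols are told apart only by their surroundings; this would give the 11,15-dione and lose the C11 stereocentre. Fallback, differentiating by acylation before oxidation, from 32 to 33: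
- Chloroacetic anhydride (1 equiv, pyridine, −20 °C) esterifies the more accessible C15 hydroxyl to the chloroacetate F6.
- Et3SiOTf and 2,6-lutidine silylate C11 to give F7.
- Thiourea and NaHCO3 remove the chloroacetate without forming an alkoxide, giving the C15 alcohol F8.
- Periodinane oxidation gives the ketone F9.
- Brief HF·pyridine in pyridine removes the secondary triethylsilyl ether before the primary silyl ethers and returns to 33.

**Step 12.** The oxidation may occur with allylic transposition (oxygen delivered to C9), the hindered alkene may convert slowly, or over-oxidation may occur. Fallback without C–H oxidation: from 13, dehydrogenation with IBX gives the 7-en-9-one F10; nucleophilic epoxidation (H2O2, NaOH) gives the epoxy ketone F11; hydrazine and acetic acid (Wharton transposition) give the 8-en-7-ol F12; MnO2 oxidation returns to 16.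

**Step 3.** Trapping of the lithium enolate by gaseous formaldehyde may be incomplete (polymerisation of the aldehyde, proton transfer to the enolate, retro-aldol on work-up). Fallback: from 5, the same reduction is quenched with Me3SiCl/Et3N to give the silyl enol ether F13. This is hydroxymethylated with aqueous formaldehyde and catalytic Yb(OTf)3 in THF/water (Mukaiyama aldol), with the same facial preference, and returns to 6.

## Further compounds

F1 | step 20 | (Z)-hydroxy acid aldehyde (C7 acid, C6 aldehyde, free C20 hydroxyl) | OC(=O)/C(CC(CC=C)CC=C)=C\[C@@]1(CCC[C@](C)(CO[Si](c2ccccc2)(c3ccccc3)C(C)(C)C)[C@H]1C=O)CO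
F2 | step 24 | mono-aldehyde with one allyl arm retained (productive C13 epimer) | C=CC[C@H](CC=O)CC1=C[C@@]2(CCC[C@](C)(CO[Si](c3ccccc3)(c4ccccc4)C(C)(C)C)[C@H]2CO[Si](C)(C)C(C)(C)C)COC1=O
F3 | step 24 | ring C hydroxy lactone with 13-allyl (C8 epimer mixture, C8 left undefined) | C=CC[C@@H]1C[C@@H](O)[C@@H]2C(C(=O)OC[C@]23CCC[C@](C)(CO[Si](c4ccccc4)(c5ccccc5)C(C)(C)C)[C@H]3CO[Si](C)(C)C(C)(C)C)C1
F4 | step 24 | lactone trimethylsilyl ketene acetal with C11 trimethylsilyl ether | C=CC[C@@H]1C[C@@H](O[Si](C)(C)C)[C@@H]2C(=C(O[Si](C)(C)C)OC[C@]23CCC[C@](C)(CO[Si](c4ccccc4)(c5ccccc5)C(C)(C)C)[C@H]3CO[Si](C)(C)C(C)(C)C)C1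
F5 | step 24 | 15-methylene bicyclooctane with C11 trimethylsilyl ether | C1C(=C)[C@]23C[C@H]1C[C@@H](O[Si](C)(C)C)[C@H]2[C@@]1(CCC[C@](C)(CO[Si](c4ccccc4)(c5ccccc5)C(C)(C)C)[C@H]1CO[Si](C)(C)C(C)(C)C)COC3=O
F6 | step 25 | 15-chloroacetate of 32 | C1[C@H](OC(=O)CCl)[C@]23C[C@H]1C[C@@H](O)[C@H]2[C@@]1(CCC[C@](C)(CO[Si](c4ccccc4)(c5ccccc5)C(C)(C)C)[C@H]1CO[Si](C)(C)C(C)(C)C)COC3=O
F7 | step 25 | 15-chloroacetate 11-triethylsilyl ether | C1[C@H](OC(=O)CCl)[C@]23C[C@H]1C[C@@H](O[Si](CC)(CC)CC)[C@H]2[C@@]1(CCC[C@](C)(CO[Si](c4ccccc4)(c5ccccc5)C(C)(C)C)[C@H]1CO[Si](C)(C)C(C)(C)C)COC3=O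
F8 | step 25 | 15-alcohol 11-triethylsilyl ether | C1[C@H](O)[C@]23C[C@H]1C[C@@H](O[Si](CC)(CC)CC)[C@H]2[C@@]1(CCC[C@](C)(CO[Si](c4ccccc4)(c5ccccc5)C(C)(C)C)[C@H]1CO[Si](C)(C)C(C)(C)C)COC3=O
F9 | step 25 | 15-ketone 11-triethylsilyl ether | C1C(=O)[C@]23C[C@H]1C[C@@H](O[Si](CC)(CC)CC)[C@H]2[C@@]1(CCC[C@](C)(CO[Si](c4ccccc4)(c5ccccc5)C(C)(C)C)[C@H]1CO[Si](C)(C)C(C)(C)C)COC3=O
F10 | step 12 | 7-en-9-one | CC(C)(C)[Si](C)(C)OC[C@@]12CCC[C@](C)(CO[Si](c4ccccc4)(c5ccccc5)C(C)(C)C)[C@H]1CC=CC2=O
F11 | step 12 | 7,8-epoxy-9-ketone (epoxide anti to C20) | CC(C)(C)[Si](C)(C)OC[C@@]12CCC[C@](C)(CO[Si](c4ccccc4)(c5ccccc5)C(C)(C)C)[C@H]1C[C@@H]3O[C@@H]3C2=O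
F12 | step 12 | 8-en-7-ol (hydroxyl anti to C20) | CC(C)(C)[Si](C)(C)OC[C@@]12CCC[C@](C)(CO[Si](c4ccccc4)(c5ccccc5)C(C)(C)C)[C@H]1C[C@H](O)C=C2
F13 | step 3 | C3 trimethylsilyl enol ether (C3=C4) of the trans-fused reduction product | C=CC[C@@]12CCC(O[Si](C)(C)C)=C(C)[C@H]1CCCC23OCCO3
A1 | alternative 1 | bicyclo[3.2.1]octan-11-one spirolactone with C15 methoxymethyl ether and C6, C18 silyl ethers | C1[C@H](OCOC)[C@]23C[C@H]1CC(=O)[C@H]2[C@@]1(CCC[C@](C)(CO[Si](C)(C)C(C)(C)C)[C@H]1CO[Si](C)(C)C(C)(C)C)COC3=O
A2 | alternative 2 | ring A cyclohexene carboxylic acid (C6 acid on C5, C2=C3, C4 benzyloxymethyl, C10 bearing CH2SiMe2Ph and a 3-(4-methoxybenzyloxy)propyl chain) | COc1ccc(COCCC[C@@]2(CC=C[C@](C)(COCc3ccccc3)[C@H]2C(=O)O)C[Si](C)(C)c3ccccc3)cc1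
A3 | alternative 3 | tetracyclic spirolactone 11,15-dione with C6 aldehyde and C18 silyl ether | C1C(=O)[C@]23C[C@H]1CC(=O)[C@H]2[C@@]1(CCC[C@](C)(CO[Si](C)(C)C(C)(C)C)[C@H]1C=O)COC3=O
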